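**Retrosynthetic overview**
1. C6'=C7': a last-step E-selective cross-metathesis joins the east fragment 9 (terminal olefin, acylpyranone complete) and the west fragment 15 (α-propenyl acid), with no protecting groups.
2. East fragment: the C3–C1' bond comes from DCC/DMAP O-acylation and O→C acyl shift of acid 5 onto dihydropyranone 7.
3. West fragment: the C7'–C8' bond and the C8' stereocentre come from amine-catalysed enantioselective α-alkenylation of (S)-4-methylhexanal 12, then oxidation.
4. C4' and C10' both come from one batch of (R)-citronellal 2, made from achiral citral by organocatalytic transfer hydrogenation (first stereocentre); 2 → 5 by Wittig and ozonolysis/oxidation, 2 → 12 by Wolff–Kishner and ozonolysis.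
5. Ring: the only ring is not built but bought as the aromatic pyrone 6; its C6 stereocentre is set by a new Brønsted-acid-catalysed asymmetric transfer hydrogenation (step 4) before acylation.

Locants: C1' is the ketone carbon on the ring and the chain runs out to C12' (ethyl end); the ring is numbered as 2H-pyran-2-one. The target is 4'R, 8'S, 10'S, 6R with a 6'E olefin.
Assumption: commercial citral (geranial/neral mixture) is used as such, because the E and Z iminium ions equilibrate faster than hydride transfer and converge on one enantiomer.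
Note: 2 is expected at about 90% ee; because both chain halves come from it, the main diastereomer is enantiomerically upgraded on union and the roughly 10% of minor diastereomers are removed by chromatography at 15 and 16.

**Route**

Step 1
Reactants: 1 citral (3,7-dimethylocta-2,6-dienal; E/Z mixture)
Product: 2 (R)-citronellal [(3R)-3,7-dimethyloct-6-enal]
Conditions: Hantzsch ester (diethyl 2,6-dimethyl-1,4-dihydropyridine-3,5-dicarboxylate, 1.1 equiv), morpholinium (R)-TRIP phosphate (20 mol%), 1,4-dioxane, 50 °C, 24 h
Reagents that add atoms: none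
Why: Iminium-ion organocatalytic transfer hydrogenation (counteranion-directed): the chiral TRIP phosphate paired with the morpholinium iminium of 1 directs hydride from the Hantzsch ester to one face of C3, setting the 3R methyl stereocentre (later C4' and C10'), while the isolated trisubstituted olefin is inert.

Step 2
Reactants: 2 (R)-citronellal
Product: 3 (4R)-4,8-dimethylnona-1,7-diene
Conditions: Ph3PCH3Br, KOtBu, THF, 0 °C → rt
Reagents that add atoms: methyltriphenylphosphonium bromide, C[P+](c1ccccc1)(c1ccccc1)c1ccccc1.[Br-]
Why: Wittig methylenation of the aldehyde installs the terminal olefin (C6'), and the β-stereocentre cannot epimerise.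

Step 3
Reactants: 3 (4R)-4,8-dimethylnona-1,7-diene
Product: 5 (4R)-4-methylhept-6-enoic acid, via (4R)-4-methylhept-6-enal 4 (not isolated)
Conditions: O3 (1.0 equiv, Sudan Red 7B endpoint), CH2Cl2, −78 °C; Me2S, −78 °C → rt; then NaClO2, NaH2PO4, 2-methyl-2-butene, tBuOH/H2O, 0 °C → rt
Reagents that add atoms: ozone, [O-][O+]=O; sodium chlorite, [Na+].[O-]Cl=O
Why: Chemoselective ozonolysis of the electron-rich trisubstituted olefin (markedly faster than the monosubstituted vinyl group, dye-indicated endpoint) followed by Pinnick oxidation of the crude aldehyde gives the C1' acid with the stereocentre untouched.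

Step 4
Reactants: 6 4-hydroxy-6-methyl-2H-pyran-2-one (triacetic acid lactone)
Product: 7 (6R)-4-hydroxy-6-methyl-5,6-dihydro-2H-pyran-2-one
Conditions: Hantzsch ester (1.3 equiv), (R)-3,3'-bis(2,4,6-triisopropylphenyl)-BINOL N-triflylphosphoramide (10 mol%), 5 Å MS, 1,2-dichloroethane/1,4-dioxane (4:1), 50 °C
Reagents that add atoms: none
Why: Proposed new method: the strong chiral Brønsted acid protonates the pyrone carbonyl to a 2,4-dihydroxypyrylium ion held as a contact ion pair with the phosphoramidate, the Hantzsch ester (hydrogen-bonded through N–H to the same anion) delivers hydride to C6 inside the chiral pocket, and the resulting 6H-pyran-2,4-diol tautomerises irreversibly to the enolised β-keto lactone 7, which cannot re-form a pyrylium ion and is not reduced further; the C6 configuration (R wanted) is fixed by the catalyst antipode, to be chosen by screening both; the closest known reaction type is chiral phosphoric acid/Hantzsch ester transfer hydrogenation of quinolines, pyridines and benzopyrylium-type cations (asymmetric ion-pair catalysis), not yet shown on 2-pyrones.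

Step 5
Reactants: 5 (4R)-4-methylhept-6-enoic acid; 7 (6R)-4-hydroxy-6-methyl-5,6-dihydro-2H-pyran-2-one
Product: 9 (6R)-4-hydroxy-6-methyl-3-[(4R)-4-methylhept-6-enoyl]-5,6-dihydro-2H-pyran-2-one, via O-acyl enol ester 8 (not isolated)
Conditions: DCC (1.1 equiv), DMAP (0.3 equiv), CH2Cl2, 0 °C → rt, 16 h
Reagents that add atoms: none
Why: Steglich O-acylation of the vinylogous acid followed by DMAP-mediated O→C acyl migration (Fries-type, through an acylpyridinium/enolate pair) gives the hydrogen-bonded 3-acyl tricarbonyl, and neither stereocentre is acidic under these conditions.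

Step 6
Reactants: 2 (R)-citronellal
Product: 11 (6S)-2,6-dimethyloct-2-ene, via (R)-citronellal hydrazone 10 (not isolated)
Conditions: N2H4·H2O, KOH, diethylene glycol, 130 °C → 200 °C, product distilled out
Reagents that add atoms: none
Why: Wolff–Kishner reduction (Huang–Minlon) turns the aldehyde into the C12' methyl group; the stereocentre is β to the carbonyl and is not epimerised (it becomes S only through the change in CIP priorities).

Step 7
Reactants: 11 (6S)-2,6-dimethyloct-2-ene
Product: 12 (4S)-4-methylhexanal
Conditions: O3, CH2Cl2, −78 °C; Me2S, −78 °C → rt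
Reagents that add atoms: ozone, [O-][O+]=O
Why: Ozonolysis with reductive work-up cleaves the only olefin to the aldehyde whose carbonyl carbon becomes the C8' carboxyl.

Step 8
Reactants: 12 (4S)-4-methylhexanal; 13 (E)-prop-1-en-1-ylboronic acid
Product: 14 (2S,4S)-4-methyl-2-[(E)-prop-1-en-1-yl]hexanal
Conditions: 13 (1.5 equiv), Cu(OAc)2 (30 mol%), (2R,5R)-5-benzyl-2-tert-butyl-3-methylimidazolidin-4-one·TFA (20 mol%), O2 (1 atm), 4 Å MS, EtOAc, 23 °C; crude product taken on at once
Reagents that add atoms: none
Why: Enamine/divalent-copper dual-catalytic oxidative α-alkenylation (Chan–Lam-type transmetalation, then enamine capture and reductive elimination with retention of olefin geometry): the benzyl and tert-butyl groups of the (2R,5R)-catalyst shield the Si face of the E-enamine so the alkenyl group is delivered to the Re face, giving 2S (C8') under catalyst control regardless of the remote C4 centre.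

Step 9
Reactants: 14 (2S,4S)-4-methyl-2-[(E)-prop-1-en-1-yl]hexanal
Product: 15 (2S,4S)-4-methyl-2-[(E)-prop-1-en-1-yl]hexanoic acid
Conditions: NaClO2, NaH2PO4, 2-methyl-2-butene, tBuOH/H2O, 0 °C
Reagents that add atoms: sodium chlorite, [Na+].[O-]Cl=O
Why: Pinnick oxidation under buffered, mildly acidic conditions converts the sensitive β,γ-unsaturated aldehyde into the acid without epimerising C2 or moving the double bond.

Step 10
Reactants: 9 (6R)-4-hydroxy-6-methyl-3-[(4R)-4-methylhept-6-enoyl]-5,6-dihydro-2H-pyran-2-one; 15 (2S,4S)-4-methyl-2-[(E)-prop-1-en-1-yl]hexanoic acid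
Product: 16 (2S,3E,6R)-9-[(6R)-4-hydroxy-6-methyl-2-oxo-5,6-dihydro-2H-pyran-3-yl]-6-methyl-2-[(2S)-2-methylbutyl]-9-oxonon-3-enoic acid (CNP0241663.1)
Conditions: 15 (2 equiv), RuCl2(H2IMes)(=CH-C6H4-2-OiPr) (second-generation Hoveyda–Grubbs catalyst, 2 × 5 mol%), 1,4-benzoquinone (10 mol%), CH2Cl2, 40 °C, N2 sparge
Reagents that add atoms: none
Why: Olefin cross-metathesis exchanges the terminal CH2 of 9 with the ethylidene end of 15 and is driven by loss of propene; the α-branched allylic centre favours the E olefin under thermodynamic control, the ruthenium carbene tolerates the free acid and the chelated enol, benzoquinone suppresses Ru–H double-bond migration, and no stereocentre is touched.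

**Compound list**
1 | citral (3,7-dimethylocta-2,6-dienal, E/Z mixture) | CC(C)=CCCC(C)=CC=O | starting material
2 | (R)-citronellal [(3R)-3,7-dimethyloct-6-enal] | O=CC[C@H](C)CCC=C(C)C | intermediate
3 | (4R)-4,8-dimethylnona-1,7-diene | C=CC[C@H](C)CCC=C(C)C | intermediate
4 | (4R)-4-methylhept-6-enal | C=CC[C@H](C)CCC=O | intermediate
5 | (4R)-4-methylhept-6-enoic acid | C=CC[C@H](C)CCC(=O)O | intermediate
6 | 4-hydroxy-6-methyl-2H-pyran-2-one (triacetic acid lactone) | CC1=CC(O)=CC(=O)O1 | starting material
7 | (6R)-4-hydroxy-6-methyl-5,6-dihydro-2H-pyran-2-one | O=C1C=C(O)C[C@@H](C)O1 | intermediate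
8 | (2R)-2-methyl-6-oxo-3,6-dihydro-2H-pyran-4-yl (4R)-4-methylhept-6-enoate (O-acyl enol ester) | C=CC[C@H](C)CCC(=O)OC1=CC(=O)O[C@H](C)C1 | intermediate
9 | (6R)-4-hydroxy-6-methyl-3-[(4R)-4-methylhept-6-enoyl]-5,6-dihydro-2H-pyran-2-one | C=CC[C@H](C)CCC(=O)C1=C(O)C[C@@H](C)OC1=O | intermediate
10 | (R)-citronellal hydrazone [(1E,3R)-(3,7-dimethyloct-6-en-1-ylidene)hydrazine] | N/N=C/C[C@H](C)CCC=C(C)C | intermediate
11 | (6S)-2,6-dimethyloct-2-ene | CC[C@H](C)CCC=C(C)C | intermediate
12 | (4S)-4-methylhexanal | CC[C@H](C)CCC=O | intermediate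
13 | (E)-prop-1-en-1-ylboronic acid | C/C=C/B(O)O | starting material
14 | (2S,4S)-4-methyl-2-[(E)-prop-1-en-1-yl]hexanal | CC[C@H](C)C[C@@H](/C=C/C)C=O | intermediate
15 | (2S,4S)-4-methyl-2-[(E)-prop-1-en-1-yl]hexanoic acid | CC[C@H](C)C[C@@H](/C=C/C)C(=O)O | intermediate
16 | (2S,3E,6R)-9-[(6R)-4-hydroxy-6-methyl-2-oxo-5,6-dihydro-2H-pyran-3-yl]-6-methyl-2-[(2S)-2-methylbutyl]-9-oxonon-3-enoic acid | CC[C@H](C)C[C@@H](/C=C/C[C@H](C)CCC(=O)C1=C(O)C[C@@H](C)OC1=O)C(=O)O | target

**Step count and risks**
Total: 10 steps. Longest linear sequence: 6 steps (1 → 2 → 11 → 12 → 14 → 15 → 16, i.e. steps 1, 6, 7, 8, 9, 10).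

Step 4 (the proposed new transfer hydrogenation) is the most uncertain. The pyrone is weakly basic, so little pyrylium ion may form; the Hantzsch pyridine by-product may tie up the acid; and the ee is unknown. The fallback sets out from 6 and comes back at 7. It replaces the metal-free ionic hydride transfer with inner-sphere hydrogenation by H2 on a chiral ruthenium diphosphine complex, Ru(OAc)2(MeO-BIPHEP) (ligand antipode that gives 6R), H2 (60 bar), MeOH, 60 °C. This reduction of the C5=C6 bond of this very pyrone is known and highly enantioselective. It makes no new compound (entry F0).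

Step 8 may fail because the simple alkyl-substituted boronic acid could transmetalate or couple poorly, and because aldehyde 14 can racemise or slip into conjugation before oxidation. The fallback sets out from 12 and comes back at 16. It replaces the copper-mediated two-electron alkenylation with the organo-SOMO (enamine radical-cation) pathway and a styryl donor. Compound 12 with potassium (E)-styryltrifluoroborate, the same (2R,5R)-imidazolidinone·TFA (20 mol%), (NH4)2Ce(NO3)6 (2.5 equiv) and NaHCO3 in DME at −50 °C gives (2S,4S)-4-methyl-2-[(E)-2-phenylethenyl]hexanal F1. Pinnick oxidation as in step 9 gives (2S,4S)-4-methyl-2-[(E)-2-phenylethenyl]hexanoic acid F2. Cross-metathesis of F2 with 9 under the step 10 conditions, with styrene leaving in place of propene, gives 16.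

Step 10 may fail because the chelating acylpyranone and the free acid could slow the ruthenium catalyst, the branched partner is sluggish, and E/Z mixtures or double-bond migration are possible. The fallback sets out from 15 and 5 and comes back at 16. It moves the metathesis ahead of the pyranone acylation and runs it on two simple partners with the C8' acid masked. Compound 15 with tert-butyl 2,2,2-trichloroacetimidate and catalytic BF3·OEt2 in cyclohexane/CH2Cl2 gives tert-butyl (2S,4S)-4-methyl-2-[(E)-prop-1-en-1-yl]hexanoate F3. Cross-metathesis of F3 with acid 5 under the same ruthenium catalyst gives (4R,6E,8S,10S)-8-(tert-butoxycarbonyl)-4,10-dimethyldodec-6-enoic acid F4. DCC/DMAP acylation of 7 with F4 as in step 5 gives tert-butyl (2S,3E,6R)-9-[(6R)-4-hydroxy-6-methyl-2-oxo-5,6-dihydro-2H-pyran-3-yl]-6-methyl-2-[(2S)-2-methylbutyl]-9-oxonon-3-enoate F5. TFA/CH2Cl2 at 0 °C then gives 16.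

**Further compounds**
F0 | step 4 | none | none
F1 | step 8 | (2S,4S)-4-methyl-2-[(E)-2-phenylethenyl]hexanal | CC[C@H](C)C[C@@H](/C=C/c1ccccc1)C=O
F2 | step 8 | (2S,4S)-4-methyl-2-[(E)-2-phenylethenyl]hexanoic acid | CC[C@H](C)C[C@@H](/C=C/c1ccccc1)C(=O)O
F3 | step 10 | tert-butyl (2S,4S)-4-methyl-2-[(E)-prop-1-en-1-yl]hexanoate | CC[C@H](C)C[C@@H](/C=C/C)C(=O)OC(C)(C)C
F4 | step 10 | (4R,6E,8S,10S)-8-(tert-butoxycarbonyl)-4,10-dimethyldodec-6-enoic acid | CC[C@H](C)C[C@@H](/C=C/C[C@H](C)CCC(=O)O)C(=O)OC(C)(C)C
F5 | step 10 | tert-butyl (2S,3E,6R)-9-[(6R)-4-hydroxy-6-methyl-2-oxo-5,6-dihydro-2H-pyran-3-yl]-6-methyl-2-[(2S)-2-methylbutyl]-9-oxonon-3-enoate | CC[C@H](C)C[C@@H](/C=C/C[C@H](C)CCC(=O)C1=C(O)C[C@@H](C)OC1=O)C(=O)OC(C)(C)C
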